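## Structural features

The target joins a 2-methoxy-3,5-dimethylpyran-4-one, through its C6, to C8 of a cis-fused bicyclo[4.2.0]octane. The bicycle is numbered C1 (fusion CH), C2 (C–CH3, O), C3 (=CH), C4 (=C–CH3), C5 (CH–O), C6 (fusion C–CH3), C7 (CH–CH3), C8 (C–CH3, pyranone). C2 and C5 are tied by an O–O bridge, so the six-membered ring is a 2,3-dioxabicyclo[2.2.2]oct-5-ene fused to the cyclobutane along C1–C6. Six stereocentres are contiguous (C2, C1, C8, C7, C6, C5), three of them fully substituted. The methyls on C6, C7 and C8 and H-1 share the convex face of the cyclobutane, the pyranone lies on the concave face, and the peroxide lies on the face of the six-membered ring away from the cyclobutane. Fragile groups are the peroxide (reductants, base at C5–H, heat, metal ions), the cyclohexadiene that precedes it (acid; on warming it opens reversibly to a cyclooctatriene, which can invert the ring fusion) and the vinylogous-ester pyranone (strong acid). The real difficulty is the fully alkylated cyclobutane with two quaternary carbons and three mutually cis methyls, together with its absolute configuration. The key step exploits the C1–C8 perimeter: it carries methyls on the alternate carbons C2, C4, C6 and C8, the pattern of 1,3,5,7-tetramethylcyclooctatetraene, so only the C7 methyl and the carbonyl carbon on C8 have to be added across two adjacent perimeter carbons before C1–C6 closes.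

## Logic of the disconnections

21 is cut at C2–O and C5–O. This removes the only group that cannot survive further chemistry and leads to the diene 20. The forward [4+2] photo-oxygenation must take the diene face away from the cyclobutane.

20 is cut at the O–CH3 bond of the methoxy group, giving 19. The forward methylation must choose the C2 carbonyl oxygen of the hydroxypyranone over the C4 hydroxyl.

19 is cut at the ring O–C(=O) bond, which unfolds the heterocycle to the open triketide 18. The forward step is a lactonization that needs only base.

18 is cut at the C–C bond between the acyl carbon on C8 and the chain. This separates the whole pyranone carbon set as 15 (through its dianion 17) from the bicyclic acid 14 (through 16). The forward step demands C-acylation at the γ-carbon of 17 by a hindered acyl donor.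

14 is traced, without cutting a skeletal bond, to racemic 11 by way of the salt 13 formed with 12. 11 is then cut at the ester O–CH3 bond to give 10. Placing the resolution on the first crystalline acid keeps every later step enantiopure. The ester cleavage must avoid the hindered carbonyl.

10 is cut at C1–C6 (retro-6π), giving the monocyclic triene 9 and removing two stereocentres. The forward closure must be disrotatory, which gives the cis fusion, and must settle on the fusion diastereomer with the ester under the diene.

9 is cut at C7–CH3 and C8–C(=O), leading to 4, 5 and 6 through the anions 7 and 8. This is the strategic simplification: the whole perimeter with four of its five methyls comes from one symmetrical hydrocarbon. The forward step must methylate a CH carbon once and then acylate the adjacent methyl-bearing terminus anti to the new methyl.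

4 is cut into two diene halves: both lactone bridges are restored to give 2 (loss of CO2 runs through 3), and 2 is cut at its two inter-ring C–C bonds to two molecules of 1. The forward steps need the head-to-tail sense of dimerization only.

## Other disconnections considered

Alternative 1: The cut removes the two cyclobutane bonds C1–C8 and C6–C7 and hangs the C7–C8 unit as an (E)-2-methylbut-2-enyl ether on the quaternary carbon (target C2) of the achiral para-quinol ether A1. In the forward step, excitation of A1 (visible light with a chiral oxazaborolidine-type Lewis acid, or a triplet sensitizer) would add one of the two enantiotopic enone double bonds across the tethered alkene. The product is the tricyclic enone ether A2, with the cyclobutane and a tetrahydrofuran closed together.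
- In its favour: C1, C6, C7, C8 and C2 are set in one step. The cis fusion is enforced by the tether and is not left to a valence-tautomer equilibrium. Absolute configuration would come from a catalyst and not from a resolution that discards half the material. On these three points it is the better plan. A1 is also short to make.
- Against it here: a triplet enone cycloaddition closes through a 1,4-diradical, so the E geometry of the side chain does not secure C7. 4,4-Disubstituted cyclohexa-2,5-dienones have an efficient competing photorearrangement to bicyclo[3.1.0]hexenones. Each new bond ends at a quaternary carbon (C6, C8). The ether oxygen on C2 sits syn to the cyclobutane, opposite to the peroxide oxygen, so it cannot be retained. A2 still needs removal of the C5 carbonyl with opening of the ether to the C2–C5 diene, and two oxidations of the CH2–O carbon, before it reaches 14.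
- Comparison: on structure the alternative fixes fusion and absolute configuration more cleanly. On mechanism it rests on an excited-state step with known competing channels, while the chosen plan rests on ground-state carbanion chemistry whose regiochemistry is unproven. On step economy it is about twelve to thirteen steps against eleven, with an identical late stage, so the two are equal there.

Alternative 2: The cut is inside the pyranone, at C3–C4 and O1–C2. In the forward step, the S-tert-butyl β-keto thioester A3 would lose its thiolate to a thiophilic monovalent silver salt at room temperature. The acylketene A4 released would undergo a hetero-Diels–Alder reaction with the ynol ether A5 to give A6 (identical with 20) in one step.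
- In its favour: the methoxy group arrives in place, so the O-methylation regiochemistry question of the chosen route disappears. Conditions are neutral and mild for the diene. It would replace three steps (8–10) by two. On these late-stage points it is equal or better.
- Against it here: it says nothing about the bicyclic core, since A3 has to be made from the same resolved acid 14 through 16. A4 is an α-branched acylketene on a neopentyl-type carbon. Ketenes and ynol ethers also combine by [2+2] to cyclobutenones. A5 is volatile and sensitive. A soft silver salt meets an electron-rich diene.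
- Comparison: on structure and stereochemistry the two are equal, because no stereocentre is involved. On mechanism the chosen Claisen, lactonization and methylation sequence uses only well-established carbonyl chemistry. On step economy the alternative saves one step. It is best regarded as a possible later shortening of the chosen route and not as a competing plan.

Alternative 3: The cut is a Diels–Alder disconnection of the bicyclo[2.2.2]octenone lactone A8. In target numbering it forms C1–C2 and C3–C4 from a cyclohexa-2,4-dienone carrying the future C8 as a quaternary carbon, with C2/C3 delivered by the isopropenyl ester in A7. In the forward direction, heating A7 would give A8. A photochemical 1,3-acyl shift would then contract A8 to the cyclobutanone A9 (forming C6–C7). The C7 methyl would be installed on the ketone, and eliminative opening of the lactone would give the diene acid 14.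
- In its favour: the quaternary carbon of A7 can be set by an auxiliary-controlled Birch reductive alkylation, so no resolution is needed. The rigid tricycle fixes C1, C8 and C2 relative to one another and the fusion is unambiguous. The lactone opens to exactly 14. On absolute control and on the fusion it is the better plan.
- Against it here: the two-atom ester tether prefers a conformation that holds the dienophile away from the diene. Cyclohexa-2,4-dienones are prone to dimerize. The 1,3-acyl shift competes with oxa-di-π-methane rearrangement and decarbonylation. The C7 methyl must be introduced on a cyclobutanone flanked by two quaternary carbons, with both faces encumbered, and it has to end cis to the C6 and C8 methyls.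
- Comparison: on structure the alternative is better for fusion and absolute configuration, and worse for C7. On mechanism it has two demanding pericyclic or photochemical steps against one unproven carbanion step. On step economy it needs about eight to nine steps to 14 against seven, so the chosen plan is shorter.

Key step: step 3

## Assumptions and corrections

- Locants: the triene ester 9 carries its methyls on C1, C3, C5, C7 and C8 of the cyclooctatriene (C1 is the ester carbon). A 1,2,4,6,8 locant set would place a methyl on the CH carbon next to C1, which is a different constitution from the one the dianion delivers and the target needs.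
- The photodimer 2 is drawn as the anti (centrosymmetric) head-to-tail isomer. Its configuration has no consequence, because all four stereocentres disappear in step 2.
- 3, 9, 10 and 11 are racemic; the enantiomer that leads to 21 is drawn.
- Which antipode of the resolving amine gives the less soluble salt with the wanted acid cannot be predicted. The enantiomer of 1-phenylethylamine is chosen so that the salt of that acid crystallizes.
- Locants C1–C8 for the bicyclic compounds follow the bicyclo[4.2.0]octane numbering given above; C1 and C8 of triene 9 correspond to C8 and C7 of the bicycle.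

## Steps

Step 1
Reactants: 1 4,6-dimethylpyran-2-one (two molecules)
Product: 2 anti head-to-tail [4+4] photodimer of 1
Conditions: hν (medium-pressure Hg lamp, Pyrex), MeCN, 0.5 M, 20 °C
Reagents that add atoms: none
Why: Head-to-tail [4+4] photodimerization of the pyranone diene units (C3 and C6 of one molecule to C6 and C3 of the other), a known photoreaction of this pyranone in concentrated solution; only the head-to-tail sense matters because the new stereocentres are destroyed in step 2.

Step 2
Reactants: 2 photodimer
Product: 4 1,3,5,7-tetramethylcycloocta-1,3,5,7-tetraene, via monolactone 3 (not isolated)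
Conditions: neat melt, 180–200 °C, N2; distillation under reduced pressure
Reagents that add atoms: none
Why: Two successive retro-[4+2] extrusions, in which each lactone bridge leaves as CO2 and restores a diene unit, should give the tub-shaped tetraene with methyls on alternate carbons; loss of gas drives the reaction.

Step 3
Reactants: 4 1,3,5,7-tetramethylcycloocta-1,3,5,7-tetraene; 5 iodomethane; 6 methyl chloroformate
Product: 9 methyl rac-(1R,8R)-1,3,5,7,8-pentamethylcycloocta-2,4,6-triene-1-carboxylate (1,8-dimethyl cis), via dipotassium tetramethylcyclooctatetraenediide 7 (not isolated), via potassium pentamethylcyclooctatrienide 8 (not isolated)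
Conditions: K (2.05 equiv), THF, 25 °C; MeI (1.0 equiv, slow), −78 °C; cannulate into ClCO2Me (2 equiv), THF, −78 → −20 °C; cold aq NH4Cl; keep ≤ 0 °C
Reagents that add atoms: iodomethane, CI; methyl chloroformate, COC(=O)Cl
Why: Proposed new method: two-electron reduction of the tetraene should give the planar 10π-aromatic dianion 7, which MeI alkylates at one of its four equivalent unsubstituted carbons, and the resulting mirror-symmetric heptatrienyl-type anion 8 should then be C-acylated by ClCO2Me at a terminus of the anion (C8 or its mirror image C6, hence the racemate) next to the new sp3 carbon; the closest known reaction type is the stepwise dialkylation of cyclooctatetraene dianion with alkyl halides to 7,8-dialkylcycloocta-1,3,5-trienes. No ring is closed; only C7–CH3 and C8–CO2CH3 are formed. C7 is not yet stereogenic in 8 (mirror plane through C7 and C3), so C7 and C8 become stereocentres together in the acylation, and their relative configuration is controlled by the C7 methyl, which shields one face of the neighbouring terminus so that the chloroformate enters anti to it and leaves the ester trans to the C7 methyl, that is the two methyls cis. The step needs attack at CH and not at C–CH3 in the methylation (sterics), monoalkylation (one equivalent of MeI added slowly at −78 °C to 7, which is the stronger nucleophile), and terminal (C8/C6) instead of internal (C2/C4) acylation of 8. The last demand is the least secure because all four charge-bearing carbons of 8 carry a methyl; terminal capture is expected because it alone leaves a fully conjugated triene and is the usual course of the second alkylation in the parent series, and an internal isomer would be separable after step 4 because it cannot undergo the 6π closure. Inverse addition of 8 to excess chloroformate keeps the product ester away from unreacted carbanion.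

Step 4
Reactants: 9 triene ester
Product: 10 methyl rac-(1R,6R,7R,8S)-2,4,6,7,8-pentamethylbicyclo[4.2.0]octa-2,4-diene-8-carboxylate
Conditions: toluene (degassed), 60 °C; chromatography at 20 °C
Reagents that add atoms: none
Why: Thermal disrotatory 6π electrocyclization of the all-cis triene (cyclooctatriene–bicyclooctadiene valence tautomerism) forms C1–C6 with cis fusion; the two cis-fused diastereomers interconvert through 9, and 10 (ester and H-7 under the diene, methyls on the convex face) is expected to be favoured because the other isomer pushes the C7 and C8 methyls under the diene against the C2 methyl; the minor isomer is recycled by reheating.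

Step 5
Reactants: 10 bicyclic methyl ester
Product: 11 rac-(1R,6R,7R,8S)-2,4,6,7,8-pentamethylbicyclo[4.2.0]octa-2,4-diene-8-carboxylic acid
Conditions: NaSEt (5 equiv), DMF, 50 °C; cold 1 M HCl
Reagents that add atoms: none
Why: SN2 demethylation by thiolate at the ester methyl does not require access to the hindered tertiary carbonyl; the diene is inert to thiolate and there is no epimerizable α-hydrogen.

Step 6
Reactants: 11 racemic acid; 12 1-phenylethylamine
Product: 13 1-phenylethylammonium (1R,6R,7R,8S)-2,4,6,7,8-pentamethylbicyclo[4.2.0]octa-2,4-diene-8-carboxylate
Conditions: 12 (1.0 equiv, the enantiomer that gives the less soluble salt with the (1R,6R,7R,8S)-acid), EtOAc/EtOH, ≤ 40 °C then 4 °C; recrystallize to constant rotation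
Reagents that add atoms: 1-phenylethylamine, CC(N)c1ccccc1
Why: Classical resolution through diastereomeric ammonium carboxylates of different solubility; this fixes the absolute configuration at C7 and C8 and, with them, at C1 and C6.

Step 7
Reactants: 13 resolved salt
Product: 14 (1R,6R,7R,8S)-2,4,6,7,8-pentamethylbicyclo[4.2.0]octa-2,4-diene-8-carboxylic acid
Conditions: 1 M HCl, Et2O, 0 °C
Reagents that add atoms: none
Why: Protonation of the carboxylate by the stronger acid partitions the free acid into ether and the amine into water; brief cold contact spares the diene.

Step 8
Reactants: 14 resolved acid; 15 methyl 2-methyl-3-oxopentanoate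
Product: 18 methyl 2,4-dimethyl-3,5-dioxo-5-[(1R,6R,7R,8S)-2,4,6,7,8-pentamethylbicyclo[4.2.0]octa-2,4-dien-8-yl]pentanoate, via acid chloride 16 (not isolated), via dilithium keto ester dianion 17 (not isolated)
Conditions: 14, 1-chloro-N,N,2-trimethylprop-1-en-1-amine (1.05 equiv), CH2Cl2, 0 → 20 °C, evaporate; 15 (2.5 equiv), LDA (5.0 equiv), THF, −78 → 0 °C; add 16, −78 → −20 °C; aq NH4Cl
Reagents that add atoms: methyl 2-methyl-3-oxopentanoate, CCC(=O)C(C)C(=O)OC
Why: The α-chloroenamine makes the acid chloride under neutral conditions (no HCl near the diene), and Claisen-type C-acylation then occurs at the γ-carbon of the β-keto ester dianion, its most basic and nucleophilic site; 16 has no α-hydrogen, so no ketene can form, and the excess dianion absorbs the acidic proton of 18; the chain stereocentres are of no consequence.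

Step 9
Reactants: 18 triketide
Product: 19 4-hydroxy-3,5-dimethyl-6-[(1R,6R,7R,8S)-2,4,6,7,8-pentamethylbicyclo[4.2.0]octa-2,4-dien-8-yl]pyran-2-one
Conditions: DBU (2 equiv), toluene, 25–40 °C; cold dilute HCl
Reagents that add atoms: none
Why: Base-mediated lactonization: the enol oxygen of the C5 ketone adds to the methyl ester and methoxide leaves, giving the stable 4-hydroxypyran-2-one and erasing the two chain stereocentres.

Step 10
Reactants: 19 hydroxypyranone
Product: 20 2-methoxy-3,5-dimethyl-6-[(1R,6R,7R,8S)-2,4,6,7,8-pentamethylbicyclo[4.2.0]octa-2,4-dien-8-yl]pyran-4-one
Conditions: MeOTf (1.2 equiv), CH2Cl2, 0 → 20 °C; aq NaHCO3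
Reagents that add atoms: methyl trifluoromethanesulfonate, COS(=O)(=O)C(F)(F)F
Why: Under non-basic conditions the hard methyl donor alkylates the most basic oxygen of the neutral hydroxypyranone, the C2 carbonyl oxygen, giving a 4-hydroxy-2-methoxypyrylium ion that is protected from a second methylation and loses its proton on bicarbonate work-up to the 2-methoxypyran-4-one; this is the established O-methylation mode of 3,5-dialkyl-4-hydroxypyran-2-ones.

Step 11
Reactants: 20 pyranone diene
Product: 21 2-methoxy-3,5-dimethyl-6-[(1R,2S,5R,6R,7R,8S)-2,5-epidioxy-2,4,6,7,8-pentamethylbicyclo[4.2.0]oct-3-en-8-yl]pyran-4-one (target)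
Conditions: O2, methylene blue (cat.), hν (visible), CH2Cl2, 0 °C
Reagents that add atoms: dioxygen, O=O
Why: [4+2] cycloaddition of singlet oxygen to the s-cis-locked diene C2–C5, faster than ene reactions of the ring alkenes; oxygen should approach the convex face, away from the cyclobutane and its concave-face pyranone, which sets C2 and C5; the electron-poor pyranone is inert.

## Compound list

1 | 4,6-dimethylpyran-2-one | CC1=CC(=O)OC(C)=C1 | starting material
2 | anti head-to-tail [4+4] photodimer of 1 (cycloocta-1,5-diene core; each O–C(=O) bridge links C6 and C3 of one former pyranone; bridges on opposite faces, centrosymmetric) | O=C1O[C@@]2(C)C=C(C)[C@@H]1[C@@]1(C)C=C(C)[C@@H]2C(=O)O1 | intermediate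
3 | rac-2,4,6,9-tetramethyl-7-oxabicyclo[4.2.2]deca-2,4,9-trien-8-one (monolactone after the first loss of CO2) | O=C1O[C@@]2(C)C=C(C)[C@@H]1C(C)=CC(C)=C2 | intermediate (not isolated)
4 | 1,3,5,7-tetramethylcycloocta-1,3,5,7-tetraene | C/C1=C/C(C)=C\C(C)=C/C(C)=C\1 | intermediate
5 | iodomethane | CI | starting material
6 | methyl chloroformate | COC(=O)Cl | starting material
7 | dipotassium 1,3,5,7-tetramethylcyclooctatetraenediide | [K+].[K+].C[C-]1C=C(C)C=C(C)C=C(C)[CH-]1 | intermediate (not isolated)
8 | potassium 1,3,5,7,8-pentamethylcyclooctatrienide (C8 sp3; charge delocalized over C1–C7; achiral) | [K+].CC1[C-](C)C=C(C)C=C(C)C=C1C | intermediate (not isolated)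
9 | methyl rac-(1R,8R)-1,3,5,7,8-pentamethylcycloocta-2,4,6-triene-1-carboxylate (1- and 8-methyls cis) | COC(=O)[C@@]1(C)[C@H](C)/C(C)=C\C(C)=C/C(C)=C\1 | intermediate
10 | methyl rac-(1R,6R,7R,8S)-2,4,6,7,8-pentamethylbicyclo[4.2.0]octa-2,4-diene-8-carboxylate (cis-fused; 6-, 7-, 8-methyls and H-1 on the convex face) | COC(=O)[C@@]1(C)[C@H](C)[C@@]2(C)C=C(C)C=C(C)[C@@H]12 | intermediate
11 | rac-(1R,6R,7R,8S)-2,4,6,7,8-pentamethylbicyclo[4.2.0]octa-2,4-diene-8-carboxylic acid | OC(=O)[C@@]1(C)[C@H](C)[C@@]2(C)C=C(C)C=C(C)[C@@H]12 | intermediate
12 | 1-phenylethylamine (one enantiomer; amine stereocentre left unspecified in the SMILES of 12 and 13) | CC(N)c1ccccc1 | starting material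
13 | 1-phenylethylammonium (1R,6R,7R,8S)-2,4,6,7,8-pentamethylbicyclo[4.2.0]octa-2,4-diene-8-carboxylate | CC([NH3+])c1ccccc1.[O-]C(=O)[C@@]1(C)[C@H](C)[C@@]2(C)C=C(C)C=C(C)[C@@H]12 | intermediate
14 | (1R,6R,7R,8S)-2,4,6,7,8-pentamethylbicyclo[4.2.0]octa-2,4-diene-8-carboxylic acid | OC(=O)[C@@]1(C)[C@H](C)[C@@]2(C)C=C(C)C=C(C)[C@@H]12 | intermediate
15 | methyl 2-methyl-3-oxopentanoate | CCC(=O)C(C)C(=O)OC | starting material
16 | (1R,6R,7R,8S)-2,4,6,7,8-pentamethylbicyclo[4.2.0]octa-2,4-diene-8-carbonyl chloride | ClC(=O)[C@@]1(C)[C@H](C)[C@@]2(C)C=C(C)C=C(C)[C@@H]12 | intermediate (not isolated)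
17 | dilithium dianion of methyl 2-methyl-3-oxopentanoate (C2 and C4 deprotonated) | [Li+].[Li+].C[CH-]C(=O)[C-](C)C(=O)OC | intermediate (not isolated)
18 | methyl 2,4-dimethyl-3,5-dioxo-5-[(1R,6R,7R,8S)-2,4,6,7,8-pentamethylbicyclo[4.2.0]octa-2,4-dien-8-yl]pentanoate (chain epimers and enol forms) | COC(=O)C(C)C(=O)C(C)C(=O)[C@@]1(C)[C@H](C)[C@@]2(C)C=C(C)C=C(C)[C@@H]12 | intermediate
19 | 4-hydroxy-3,5-dimethyl-6-[(1R,6R,7R,8S)-2,4,6,7,8-pentamethylbicyclo[4.2.0]octa-2,4-dien-8-yl]pyran-2-one | O=c1oc([C@@]2(C)[C@H](C)[C@@]3(C)C=C(C)C=C(C)[C@@H]23)c(C)c(O)c1C | intermediate
20 | 2-methoxy-3,5-dimethyl-6-[(1R,6R,7R,8S)-2,4,6,7,8-pentamethylbicyclo[4.2.0]octa-2,4-dien-8-yl]pyran-4-one | COc1oc([C@@]2(C)[C@H](C)[C@@]3(C)C=C(C)C=C(C)[C@@H]23)c(C)c(=O)c1C | intermediate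
21 | 2-methoxy-3,5-dimethyl-6-[(1R,2S,5R,6R,7R,8S)-2,5-epidioxy-2,4,6,7,8-pentamethylbicyclo[4.2.0]oct-3-en-8-yl]pyran-4-one | COc1oc([C@@]2(C)[C@H](C)[C@@]3(C)[C@@H]4OO[C@@](C)(C=C4C)[C@@H]23)c(C)c(=O)c1C | target

## Step count and least certain steps

Total: 11 steps. Longest linear sequence: 11 steps (1 → 21); 5, 6, 12 and 15 are commercial inputs.

Step 3 (key step, the one that bears the label). The likeliest failures are capture of anion 8 at an internal carbon (C2/C4) to give the 1,4-pattern, approach of the chloroformate syn to the C7 methyl, a second methylation, and electron transfer from 7 to the electrophiles. All four charge-bearing carbons of 8 are methyl-substituted, so nothing in the substitution pattern separates terminal from internal attack. The fallback uses known chemistry, sets out from iodomethane 5 and comes back at 9: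
- 5 is converted with magnesium into methylmagnesium iodide F1. CuI-catalysed anti-carbomagnesiation of prop-2-yn-1-ol with F1, followed by iodinolysis, gives (Z)-3-iodo-2-methylprop-2-en-1-ol F2.
- MnO2 oxidation gives (Z)-3-iodo-2-methylprop-2-enal F3, and a Wittig reaction with methyl 2-(triphenylphosphoranylidene)propanoate gives methyl (2E,4Z)-5-iodo-2,4-dimethylpenta-2,4-dienoate F4.
- In parallel, (E)-2-methylbut-2-enal is converted by Wittig α-iodoethylidenation (ethyltriphenylphosphonium iodide, n-BuLi, I2, NaHMDS) into (2Z,4E)-2-iodo-4-methylhexa-2,4-diene F5. Iodine–lithium exchange (t-BuLi) and Me3SnCl give trimethyl[(2Z,4E)-4-methylhexa-2,4-dien-2-yl]stannane F6.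
- Stille coupling of F4 and F6 (Pd(PPh3)4, CuI, DMF) gives methyl (2E,4Z,6Z,8E)-2,4,6,8-tetramethyldeca-2,4,6,8-tetraenoate F7. Its thermal conrotatory 8π closure between C2 and C9 should give 9 with the two methyls cis, as the orbital-symmetry rule requires for the E,Z,Z,E geometry.

Step 4. The equilibrium between the two cis-fused diastereomers may lie unfavourably, or the two may not separate, since both relieve different methyl–methyl contacts. The fallback sets out from 11 (obtained as the fusion mixture by running step 5 on unseparated material) and comes back at 11 as a single fusion isomer. Iodolactonization (I2, KI, NaHCO3, 0 °C) can engage only the isomer whose carboxyl is syn to C2, giving the neutral iodolactone F8, which is separated from the unreacted carboxylate by extraction. Zn in AcOH/Et2O then returns the diene acid by reductive elimination. The unreacted isomer is re-equilibrated by warming.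

Step 6. Salt formation may fail to give a crystalline or sufficiently enriched diastereomer. The fallback sets out from racemic 10 and comes back at 14: the ester is separated by preparative chromatography on a polysaccharide chiral stationary phase, and step 5 on the wanted enantiomer gives 14 directly.

Step 8. C-acylation by the neopentyl-type acid chloride may be slow, so that proton transfer and O-acylation win. The fallback sets out from 14 and comes back at 18. LiAlH4 reduction gives [(1R,6R,7R,8S)-2,4,6,7,8-pentamethylbicyclo[4.2.0]octa-2,4-dien-8-yl]methanol F9. Dess–Martin oxidation gives the carbaldehyde F10. Aldol addition of dianion 17 gives the hydroxy keto ester F11, and a second Dess–Martin oxidation gives 18.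

Step 10. Methylation may occur on the C4 oxygen (giving the 4-methoxypyran-2-one), a second methylation may follow, or the acid released may damage the diene. The fallback sets out from 18 and comes back at 20: cyclodehydration of the triketide with PPh3/CCl4 activates the enol of the C5 ketone, so the ester carbonyl oxygen closes the ring and the O-methyl group is kept. This bypasses 19.

## Further compounds

F1 | step 3 | methylmagnesium iodide | C[Mg]I
F2 | step 3 | (Z)-3-iodo-2-methylprop-2-en-1-ol | OC/C(C)=C\I
F3 | step 3 | (Z)-3-iodo-2-methylprop-2-enal | O=C/C(C)=C\I
F4 | step 3 | methyl (2E,4Z)-5-iodo-2,4-dimethylpenta-2,4-dienoate | COC(=O)/C(C)=C/C(C)=C\I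
F5 | step 3 | (2Z,4E)-2-iodo-4-methylhexa-2,4-diene | C/C=C(C)/C=C(/C)I
F6 | step 3 | trimethyl[(2Z,4E)-4-methylhexa-2,4-dien-2-yl]stannane | C/C=C(C)/C=C(/C)[Sn](C)(C)C
F7 | step 3 | methyl (2E,4Z,6Z,8E)-2,4,6,8-tetramethyldeca-2,4,6,8-tetraenoate | COC(=O)/C(C)=C/C(C)=C\C(C)=C/C(C)=C/C
F8 | step 4 | rac-iodolactone of 11 (carboxyl oxygen on C2, iodine on C3 trans to it, C4=C5 retained) | O=C1O[C@]2(C)[C@@H](I)C(C)=C[C@]3(C)[C@@H](C)[C@@]1(C)[C@H]23
F0 | step 6 | none | none
F9 | step 8 | [(1R,6R,7R,8S)-2,4,6,7,8-pentamethylbicyclo[4.2.0]octa-2,4-dien-8-yl]methanol | OC[C@@]1(C)[C@H](C)[C@@]2(C)C=C(C)C=C(C)[C@@H]12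
F10 | step 8 | (1R,6R,7R,8S)-2,4,6,7,8-pentamethylbicyclo[4.2.0]octa-2,4-diene-8-carbaldehyde | O=C[C@@]1(C)[C@H](C)[C@@]2(C)C=C(C)C=C(C)[C@@H]12
F11 | step 8 | methyl 5-hydroxy-2,4-dimethyl-3-oxo-5-[(1R,6R,7R,8S)-2,4,6,7,8-pentamethylbicyclo[4.2.0]octa-2,4-dien-8-yl]pentanoate (diastereomer mixture) | COC(=O)C(C)C(=O)C(C)C(O)[C@@]1(C)[C@H](C)[C@@]2(C)C=C(C)C=C(C)[C@@H]12
F0 | step 10 | none | none
A1 | alternative 1 | 2,4,6-trimethyl-4-[(E)-2-methylbut-2-enyloxy]cyclohexa-2,5-dien-1-one | C/C=C(\C)COC1(C)C=C(C)C(=O)C(C)=C1
A2 | alternative 1 | tricyclic enone ether (cyclobutane fused to the cyclohexenone, bridged by a tetrahydrofuran) | C1O[C@]2(C)C=C(C)C(=O)[C@]3(C)[C@@H](C)[C@@]1(C)[C@H]23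
A3 | alternative 2 | S-tert-butyl 2-methyl-3-oxo-3-[(1R,6R,7R,8S)-2,4,6,7,8-pentamethylbicyclo[4.2.0]octa-2,4-dien-8-yl]propanethioate | CC(C(=O)SC(C)(C)C)C(=O)[C@@]1(C)[C@H](C)[C@@]2(C)C=C(C)C=C(C)[C@@H]12
A4 | alternative 2 | 2-methyl-3-oxo-3-[(1R,6R,7R,8S)-2,4,6,7,8-pentamethylbicyclo[4.2.0]octa-2,4-dien-8-yl]prop-1-en-1-one (acylketene) | CC(=C=O)C(=O)[C@@]1(C)[C@H](C)[C@@]2(C)C=C(C)C=C(C)[C@@H]12
A5 | alternative 2 | 1-methoxyprop-1-yne | COC#CC
A6 | alternative 2 | 2-methoxy-3,5-dimethyl-6-[(1R,6R,7R,8S)-2,4,6,7,8-pentamethylbicyclo[4.2.0]octa-2,4-dien-8-yl]pyran-4-one (identical with 20) | COc1oc([C@@]2(C)[C@H](C)[C@@]3(C)C=C(C)C=C(C)[C@@H]23)c(C)c(=O)c1C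
A7 | alternative 3 | prop-1-en-2-yl (1R)-1,3,5-trimethyl-6-oxocyclohexa-2,4-diene-1-carboxylate | C=C(C)OC(=O)[C@]1(C)C=C(C)C=C(C)C1=O
A8 | alternative 3 | tricyclic lactone (bicyclo[2.2.2]oct-5-en-2-one bridged by the carboxylate) | O=C1O[C@]2(C)C[C@@]3(C)C=C(C)[C@@H]2[C@]1(C)C3=O
A9 | alternative 3 | cyclobutanone lactone after 1,3-acyl shift (bicyclo[4.2.0]oct-4-en-7-one, C8 carboxylate lactonized to C2) | O=C1O[C@]2(C)CC(C)=C[C@]3(C)C(=O)[C@@]1(C)[C@H]23
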